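(The earlier runs and the new flask were generated by integration for an exercise; scatter was added.)

Answer 4 questions on 2 flasks of substrate and reagent over a catalyst; the flasks differ in the time they stand.

| setting | dawn | dusk | south-west | south-east |
|---|---|---|---|---|
| substrate | 0.025 M | 0.10 M | 0.050 M | 0.050 M |
| reagent | 0.80 equiv | 0.80 equiv | 0.800 equiv | 0.800 equiv |
| free catalyst | 9.1 mol% | 9.1 mol% | 9.1 mol% | 9.1 mol% |
| remark | run made earlier | run made earlier |  |  |
| time |  |  | 25 d | 30 d |

- which of these there is most of at the end, counted by the substrate in it, south-west (catalyst intermediate C / substrate / catalyst intermediate B / product)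
- which of these there is most of at the end, counted by the substrate in it, south-east (catalyst intermediate C / substrate / catalyst intermediate B / product)
- amount of the one of these that there is most of at the end, in percent of the substrate charged, south-west
- amount of the one of these that there is most of at the end, in percent of the substrate charged, south-east

| run | time / d | catalyst intermediate C / % | product / % | substrate / % | catalyst intermediate B / % |
|---|---|---|---|---|---|
| dawn | 2.08 | 0 | 53 | 45 | 0 |
| dawn | 6.00 | 0 | 78 | 22 | 0 |
| dawn | 10.0 | 5 | 78 | 18 | 0 |
| dawn | 15.0 | 0 | 79 | 21 | 0 |
| dawn | 25.0 | 0 | 78 | 21 | 0 |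
| dawn | 30.0 | 0 | 79 | 19 | 0 |
| dusk | 5.00 | 5 | 74 | 21 | 0 |
| dusk | 10.0 | 4 | 75 | 19 | 2 |
| dusk | 15.0 | 5 | 77 | 19 | 0 |
| dusk | 20.0 | 1 | 78 | 22 | 0 |
| dusk | 25.0 | 4 | 77 | 20 | 1 |
| dusk | 30.0 | 3 | 77 | 16 | 1 |

(readings scatter by 1.5 percentage points)

At 0.800 equiv of reagent, take 80.0% as the reagent ceiling, the percent of the substrate charged that the reagent can turn over, one for one, with reagent as the limiting reagent.

Read the row at 25.0 d in each run. Substrate stands at 21% in the dawn run and 20% in the dusk run. The ceiling leaves 20.0%, so the one-for-one count fits within the scatter of 1.5 percentage points.

Now read the next columns of that row. Product is 78% in the dawn run with catalyst intermediate C at 0%, and 77% in the dusk run with catalyst intermediate C at 4%. So count catalyst intermediate C as substrate turned over but standing outside product.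

South-west starts at 0.050 M, above the dawn run and below the dusk run. Take the midway hold, 2.00%, which gives my own reckoning of 78.0% product.

Then read the early rows for speed. The dawn run has substrate down to 22% by 6.00 d, and the dusk run to 21% by 5.00 d. Both asked times, 25 d and 30 d, lie later, so expect the same product in both flasks.

The forecast gives product at 78% for south-west and product at 78.1% for south-east, on the ground that “A fourfold concentration change barely moves the plateau”.

The result is product at 77.8% in south-west and product at 77.8% in south-east, so the forecast holds. In south-east, product moves by 6 points with reagent at 0.739 equiv or at 0.862 equiv. In south-west, catalyst intermediate C holds 2.23% of the substrate charged, and the ceiling less that hold is 77.8%, the product found.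

    reagent + free catalyst → catalyst intermediate A (k = 2.50 /M/min)
    catalyst intermediate B → by-product + catalyst intermediate C (k = 0.210 /min)
    catalyst intermediate C ⇌ free catalyst + product (K = 0.120 M, k = 0.0130 /min)
    substrate + catalyst intermediate A → catalyst intermediate B (k = 0.160 /M/min)

Take a neighbour flask, the same as south-west but with 0.320 equiv of reagent. Its ceiling is 32.0%, so expect product just under that and 68.0% of substrate left. The computed flask gives product at 31.0% and substrate at 68.0%, with substrate now holding most.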